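**Assumptions:** (i) Commercial O‑protected resorcinol and catechol (1,3‑dimethoxybenzene, catechol diacetate) are used as bought; their Me/Ac groups are protecting groups only, removed in steps 4 and 8. (ii) (R)‑t‑BuPyOx is taken to give 2S by analogy with the facial model for cyclic enones (the (S)‑ligand gives (R)‑3‑aryl‑3‑methylcyclohexanones); if the sense is opposite, the (S)‑ligand is used.

## Retrosynthetic overview

1. Prokinawan ⇐ tetra‑O‑acetate by neutral deacetylation.
2. Key disconnection: C6–C1'' and C4''–C5'' are cut together, giving a 6‑iodoflavanone, isoprene and the 3‑hydroxy‑3‑methylbutyl radical (Ni‑mediated radical 1,4‑alkylarylation of the diene; sets the E‑alkene).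
3. C2–C1' (the only stereocentre) ⇐ 6‑iodochromone + B‑ring boronic acid by Pd(II)/PyOx asymmetric conjugate addition.
4. Chromone ⇐ 4‑iodo‑3,5‑dimethoxyphenol + methyl propiolate (oxa‑Michael/cycloacylation); the phenol oxygen comes from Ir C–H borylation/oxidation, the iodine from directed ortho‑lithiation.
5. Ring order: ring A (preformed resorcinol core) → ring C (pyranone) → ring B attached (preformed catechol core) → side chain last.

## Route

**Step 1**
Reactants: 1, 1,3‑dimethoxybenzene
Product: 2, 2‑iodo‑1,3‑dimethoxybenzene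
Conditions: n‑BuLi, THF, 0 °C → rt; then I2, −78 °C → rt
Reagents that add atoms: iodine, II
Why: Directed ortho‑metalation removes only the C2–H flanked by both OMe groups, and iodine quench fixes the future C6 handle on the symmetry axis of the ring.

**Step 2**
Reactants: 2, 2‑iodo‑1,3‑dimethoxybenzene
Product: 3, 4‑iodo‑3,5‑dimethoxyphenol
Conditions: [Ir(OMe)(cod)]2 (1.5 mol%), dtbpy (3 mol%), B2pin2, THF, 80 °C; then NaBO3·4H2O, THF/H2O, rt (one pot)
Reagents that add atoms: sodium perborate (oxygen source), [Na+].[Na+].O[B-]1(O)OO[B-](O)(O)OO1; B2pin2 is transient (boron not retained), CC1(C)OB(OC1(C)C)B1OC(C)(C)C(C)(C)O1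
Why: Sterically controlled Ir C–H borylation occurs at C5, the only C–H not ortho to a substituent (aryl iodides are tolerated), and perborate oxidation of the ArBpin gives the phenol without oxidising the aryl iodide.

**Step 3**
Reactants: 3, 4‑iodo‑3,5‑dimethoxyphenol; 4, methyl propiolate
Product: 5, 6‑iodo‑5,7‑dimethoxy‑4H‑chromen‑4‑one
Conditions: DABCO (10 mol%), CH2Cl2, 0 °C → rt; evaporate; Eaton's reagent (P2O5/MeSO3H), 45 °C
Reagents that add atoms: none
Why: Ruhemann‑type chromone synthesis — oxa‑Michael addition gives the aryloxyacrylate, which equilibrates E/Z in acid and undergoes intramolecular Friedel–Crafts acylation at either of the two equivalent ortho positions, so the iodine ends at C6 with no 6/8 ambiguity.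

**Step 4**
Reactants: 5, 6‑iodo‑5,7‑dimethoxy‑4H‑chromen‑4‑one
Product: 6, 6‑iodo‑4‑oxo‑4H‑chromene‑5,7‑diyl diacetate
Conditions: BBr3 (5 equiv), CH2Cl2, −78 °C → rt; aq. NaHCO3 work‑up; crude diol, Ac2O, pyridine, DMAP (cat.), rt
Reagents that add atoms: acetic anhydride, CC(=O)OC(C)=O
Why: Lewis‑acid ether cleavage is done on the achiral chromone, before any stereocentre exists, and acetylation of the crude diol gives mildly removable groups and a more electrophilic enone.

**Step 5**
Reactants: 7, 1,2‑diacetoxybenzene (catechol diacetate)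
Product: 8, (3,4‑diacetoxyphenyl)boronic acid
Conditions: [Ir(OMe)(cod)]2 (1 mol%), dtbpy (2 mol%), B2pin2, cyclohexane, 80 °C; then NaIO4, 1 M HCl, THF/H2O, rt (one pot)
Reagents that add atoms: B2pin2, CC1(C)OB(OC1(C)C)B1OC(C)(C)C(C)(C)O1; water, O
Why: Ir C–H borylation of a 1,2‑disubstituted arene is sterically directed to C4, and periodate cleavage of the pinacol ester gives the free boronic acid while the aryl acetates survive the cold dilute acid.

**Step 6**
Reactants: 6, 6‑iodo‑4‑oxo‑4H‑chromene‑5,7‑diyl diacetate; 8, (3,4‑diacetoxyphenyl)boronic acid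
Product: 9, (2S)‑2‑(3,4‑diacetoxyphenyl)‑6‑iodo‑4‑oxochroman‑5,7‑diyl diacetate
Conditions: Pd(OCOCF3)2 (5 mol%), (R)‑t‑BuPyOx (6 mol%), NH4PF6 (30 mol%), H2O (5 equiv), ClCH2CH2Cl, 60 °C
Reagents that add atoms: none
Why: Pd(II)/pyridine‑oxazoline asymmetric conjugate addition of an arylboronic acid to a chromone — the aryl–Pd(II) inserts into C2=C3 on the face set by the ligand to give C2 as S, and because the cycle is redox‑neutral Pd(II) the aryl iodide and acetates are untouched.

**Step 7 (key step)**
Reactants: 9, (2S)‑2‑(3,4‑diacetoxyphenyl)‑6‑iodo‑4‑oxochroman‑5,7‑diyl diacetate; 10, isoprene; 11, 4‑bromo‑2‑methylbutan‑2‑ol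
Product: 12, (2S)‑2‑(3,4‑diacetoxyphenyl)‑6‑[(2E)‑7‑hydroxy‑3,7‑dimethyloct‑2‑en‑1‑yl]‑4‑oxochroman‑5,7‑diyl diacetate
Conditions: NiBr2·glyme (10 mol%), dtbbpy (12 mol%), Mn (3 equiv), NaI (1 equiv), isoprene (20 equiv, ca. 2.5 M), DMA, 25 °C, sealed tube; 11 (2.5 equiv) added over 6 h
Reagents that add atoms: none
Why: Proposed new method: Ni(I) abstracts halogen from the in‑situ alkyl iodide to give the primary radical •CH2CH2C(CH3)2OH, which is intercepted by the large excess of s‑trans isoprene at C1 faster than by the dilute, di‑ortho‑substituted ArNi(II); the resulting configurationally stable allyl radical is captured by ArNi(II) and Ar–C reductive elimination from Ni(III) occurs at the unhindered CH2 terminus, forming C4''–C5'' and C6–C1'' in one operation with the E geometry inherited from s‑trans isoprene (isomerisation would need σ‑bonding at the tertiary allyl carbon); the closest known reaction type is Ni‑catalysed reductive three‑component alkylarylation of alkenes and 1,3‑dienes, together with radical 1,4‑difunctionalisation of isoprene.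

**Step 8**
Reactants: 12, the tetra‑O‑acetate from step 7
Product: 13, Prokinawan, (2S)‑2‑(3,4‑dihydroxyphenyl)‑5,7‑dihydroxy‑6‑[(2E)‑7‑hydroxy‑3,7‑dimethyloct‑2‑en‑1‑yl]chroman‑4‑one
Conditions: NH4OAc (12 equiv), MeOH/H2O (4:1), rt
Reagents that add atoms: none
Why: Neutral ammonium‑acetate deacetylation of aryl acetates near pH 7 avoids the base‑induced retro‑oxa‑Michael racemisation of C2 and the acid‑induced chroman formation or tertiary‑alcohol ionisation in the side chain.

## Compound list

1 | 1,3‑dimethoxybenzene | COc1cccc(OC)c1 | starting material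
2 | 2‑iodo‑1,3‑dimethoxybenzene | COc1cccc(OC)c1I | intermediate
3 | 4‑iodo‑3,5‑dimethoxyphenol | COc1cc(O)cc(OC)c1I | intermediate
4 | methyl propiolate | C#CC(=O)OC | starting material
5 | 6‑iodo‑5,7‑dimethoxy‑4H‑chromen‑4‑one | COc1cc2occc(=O)c2c(OC)c1I | intermediate
6 | 6‑iodo‑4‑oxo‑4H‑chromene‑5,7‑diyl diacetate | CC(=O)Oc1cc2occc(=O)c2c(OC(C)=O)c1I | intermediate
7 | 1,2‑diacetoxybenzene (catechol diacetate) | CC(=O)Oc1ccccc1OC(C)=O | starting material
8 | (3,4‑diacetoxyphenyl)boronic acid | CC(=O)Oc1ccc(B(O)O)cc1OC(C)=O | intermediate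
9 | (2S)‑2‑(3,4‑diacetoxyphenyl)‑6‑iodo‑4‑oxochroman‑5,7‑diyl diacetate | O=C1C[C@@H](c2ccc(OC(C)=O)c(OC(C)=O)c2)Oc2cc(OC(C)=O)c(I)c(OC(C)=O)c12 | intermediate
10 | isoprene (2‑methylbuta‑1,3‑diene) | C=CC(C)=C | starting material
11 | 4‑bromo‑2‑methylbutan‑2‑ol | CC(C)(O)CCBr | starting material
12 | (2S)‑2‑(3,4‑diacetoxyphenyl)‑6‑[(2E)‑7‑hydroxy‑3,7‑dimethyloct‑2‑en‑1‑yl]‑4‑oxochroman‑5,7‑diyl diacetate | O=C1C[C@@H](c2ccc(OC(C)=O)c(OC(C)=O)c2)Oc2cc(OC(C)=O)c(C/C=C(\C)CCCC(C)(C)O)c(OC(C)=O)c12 | intermediate
13 | Prokinawan | C/C(=C\Cc1c(O)cc2c(c1O)C(=O)C[C@@H](c1ccc(O)c(O)c1)O2)CCCC(C)(C)O | target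

## Summary

Total steps: 8. Longest linear sequence: 7 (steps 1 → 2 → 3 → 4 → 6 → 7 → 8).

**Steps most likely to fail, with fallbacks**

1. **Step 7 (three‑component radical coupling).**
   - Risks: direct aryl–alkyl coupling without isoprene, hydrodeiodination, minor C4‑attack regioisomer on isoprene, E/Z leakage.
   - Fallback: split the event in two. First make (E)‑7‑hydroxy‑3,7‑dimethyloct‑2‑en‑1‑yl acetate from 11, isoprene and acetate by photoexcited‑Pd radical 1,4‑carbo‑oxygenation (radical–polar crossover). Then join it to 9 by a two‑component Ni‑catalysed reductive aryl–allyl cross‑electrophile coupling.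

2. **Step 6 (asymmetric conjugate addition to a 5,7‑diacetoxy‑6‑iodochromone).**
   - Risks: low conversion or ee on this unprecedented substrate; partial acetate hydrolysis.
   - Fallback: make racemic 9 with an achiral ligand (Pd(OCOCF3)2/2,2'‑bipyridine) and obtain the 2S enantiomer by resolution — Ru–TsDPEN transfer‑hydrogenation kinetic resolution of the flavanone, or preparative chiral SFC.

3. **Step 3 (acid cycloacylation with the aryl iodide in place).**
   - Risks: protodeiodination or iodine migration in strong acid; sluggish acylium formation from the methyl ester.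
   - Fallback: change the order. Carry no halogen through ring formation (1 → 3,5‑dimethoxyphenol → 5,7‑dimethoxychromone → 5,7‑diol), acetylate the 7‑OH selectively, and introduce iodine late at C6 by iodination ortho to the free, chelated 5‑OH (BnMe3N·ICl2, CaCO3), then acetylate.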